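## The problem

Compound 23 is a single, unfused cyclohex-2-enone in which every ring carbon is functionalised. The ring is numbered C1 (ketone), C2 (alkene carbon bearing CH2OH), C3 (alkene CH), C4 (isobutyrate), C5 (isopropyl) and C6 (ester of (E)-4-hydroxy-2-methylbut-2-enoic acid); the only chain to build is that five-carbon acyl unit on the C6 oxygen. Three contiguous stereocentres, (4S,5S,6R), must be set: isopropyl at C5 is cis to the C4 oxygen and trans to the C6 oxygen. C5 carries no heteroatom and no acidifying neighbour, so it cannot be corrected later and must be set first, with absolute control. It can then steer both neighbours: C6 is alpha to the ketone and prefers to sit trans to isopropyl even under equilibration, and C4 can be made by hydride addition to a ketone. The molecule is fragile: two different esters on secondary carbinols (migration, hydrolysis), an α-acyloxy ketone, an allylic ester gamma to the enone (elimination and aromatisation under base or Lewis acid), and two primary allylic alcohols that must end up free. The enabling feature is that the C1 and C4 oxygens are para and C5–C6 is the saturated edge. Without the C5 and C6 substituents and the C2 carbon, the ring is a p-benzoquinone monoketal, an achiral dienone with two homotopic enone arms that already holds all six ring carbons with C1 and C4 differentiated as ketone and ketal.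

## Retrosynthesis

**Hydroxymethyl carbon last.** The C2–CH2OH bond of 23 is cut first, leading through silyl ether 22 to enone 21. Carrying this carbon from the start would make the dienone unsymmetrical, remove the homotopic relationship the key step relies on, and add a protecting group. Introduced last by a Morita–Baylis–Hillman reaction with formaldehyde, it needs no protection. The forward reaction must tolerate two esters and an epimerisable C6; the only other operation after it is removal of one silyl group.

**C1 parked at the alcohol level.** Enone 21 is traced to allylic alcohol 20 and its silyl ether 19. An enedione with both C1 and C4 as ketones offers no reliable way to reduce C4 only, since C1 is the more electrophilic carbonyl. C1 is therefore reduced and silylated before C4 is unveiled and re-oxidised afterwards. This costs four steps but makes the differentiation structural. The forward steps need a C1 silyl ether (TBS) that can be removed in the presence of the side-chain silyl ether (TBDPS).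

**C4 oxygen and its ester.** The C4–O acyl bond of 19 is cut to alcohol 17 and isobutyryl chloride 18. The C4–H bond of 17 is cut to enone 16, which comes from ketal 15 by hydrolysis. Ketal 15 comes from alcohol 14, the reduction product of enone 13. Making C4 from a ketone lets C5 control it, and the ketal keeps C4 inert and at the right oxidation level until then. The forward reduction must deliver hydride to the face of C4 opposite the isopropyl group.

**C6 ester.** The C6–O acyl bond of 13 is cut to ketol 7 and acid 12. Acylating C6 at once with its final acyl group avoids a temporary protecting group and any later choice between two secondary hydroxyls. Acid 12 is three steps from commercial materials: Wittig reaction of glycolaldehyde dimer 8 with ylide 9 gives 10, silylation gives 11, saponification gives 12.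

**Key disconnection.** In 7 the C5–isopropyl bond and the C6–O bond are cut together, leading to the symmetric dienone 2 and diisopropylzinc 3. Forward, a copper-catalysed enantioselective 1,4-addition gives zinc dienolate 4, silylation gives dienol ether 5, and peracid oxidation gives 6 and then 7. Cutting both bonds at once removes every stereocentre and leaves an achiral, one-step precursor. The forward reaction must select one of two enantiotopic alkene faces, stop after one addition, and oxidise C6 anti to the new isopropyl group without disturbing the ketal.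

**Dienone.** Compound 2 is cut at the second C4–OMe bond to 4-methoxyphenol 1 (oxidative dearomatisation in methanol).

## Roads not taken

**Alternative 1:** cut C5–C6 and close the ring by an intramolecular carbonyl–ene reaction. A Lewis acid such as Me2AlCl would make the glyoxal aldehyde of the acyclic (Z)-vinylglyoxal A2 react with its trisubstituted prenyl-type alkene. This forms C5–C6, the C6 hydroxyl and a C5 isopropenyl group in cyclohexenone A1.
- Merits: the C2 carbon and the C4 isobutyrate are in place before the ring forms, C1 never leaves the ketone level, and the endgame is short (selective hydrogenation of the isopropenyl group, acylation with 12, desilylation). In convergence and in avoiding the C1 redox detour this road is better than the chosen one.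
- Weak points: A2 is a doubly allylic isobutyrate next to a 1,2-dicarbonyl. A Lewis acid can ionise it, the Z-enone can isomerise, and the glyoxal hydrates readily. One stereocentre (C4) would have to control two new ones through a transition state that needs the acyloxy group axial for the 4,5-cis relation. A2 itself needs its own enantioselective synthesis with a defined Z alkene.
- Against this the chosen plan sets an achiral one-step precursor and a key step of an established reaction type.

**Alternative 2:** cut C1–C6 and C4–C5 by an inverse-demand Diels–Alder reaction. Pyrone ester A4 and the (E)-configured 4-methoxybenzyl enol ether A5 would combine under a chiral Lewis acid (for example Cu(OTf)2 with a bis(oxazoline) ligand) to give bridged lactone A3.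
- Merits: both ring bonds and the C4, C5, C6 relationships arise in one catalytic step. Trans C5/C6 follows from the enol ether geometry, and the lactone oxygen at C4 is cis to isopropyl by the endo rule. In stereochemical economy this is as good as or better than the chosen plan, which sets C4 separately.
- Weak points: the carbon that becomes C1 emerges quaternary, carrying both the ester and the lactone carbonyl, where the target needs a ketone. Both carboxyl carbons would have to be degraded, and C2 would still need hydroxymethylation. The usual fate of such adducts, loss of the bridge by decarboxylation, would also remove the C4 oxygen.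
- The chosen plan sets correct oxidation levels at C1 and C4 from the first step against this.

**Alternative 3:** cut C6–C1 and C4–C3 using the hidden twofold pseudosymmetry of the C4–C5–C6 triad. Diol A7 and bis-acetate A8 would be joined by two iridium-catalysed dehydrogenation–allylation events (a cyclometallated complex from [Ir(cod)Cl]2 and a chiral bisphosphine) to give the pseudo-C2-symmetric trans-diol A6.
- Merits: two cheap achiral pieces, no protecting groups, and the 4,5-cis/5,6-trans pattern is automatic, since a substituent between the two carbinols of a trans-1,3-diol is cis to one and trans to the other. In step count to the stereotriad this is the best of the four roads.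
- Weak points: ring closure by a second, intramolecular allylation is not an established reaction. More seriously, the two ends of A6 differ constitutionally only in their ester after acylation, yet one must become the C1 ketone and the other the C3 alkene carbon, while the exocyclic methylene must be turned into the endocyclic C2=C3 alkene with an oxygenated CH2. No reliable basis for that regiocontrol is apparent.
- The chosen plan differentiates C1 and C4 as ketone and ketal from the outset.

Key step: step 2

Assumption: the C1 carbinol centre formed in step 7 is carried without assignment (compounds 14–20), because step 13 returns it to the ketone.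
Assumption: the (S,R,R) ligand is chosen by analogy with the sense it imposes on cyclohex-2-enone; if the opposite sense is found on 2, its mirror image is used.

## Route

Step 1
Reactants: 1 4-methoxyphenol
Product: 2 4,4-dimethoxycyclohexa-2,5-dien-1-one
Conditions: PhI(OAc)2, MeOH, 0 °C → rt
Reagents that add atoms: methanol, CO
Why: Oxidative dearomatisation of a para-alkoxyphenol by a trivalent iodine reagent; methanol captures the para carbon to give the quinone monoketal. The product is achiral.

Step 2
Reactants: 2 4,4-dimethoxycyclohexa-2,5-dien-1-one, 3 diisopropylzinc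
Product: 7 (5R,6R)-6-hydroxy-4,4-dimethoxy-5-(propan-2-yl)cyclohex-2-en-1-one, via zinc dienolate 4 (not isolated), via trimethylsilyl dienol ether 5 (not isolated), via 6-trimethylsilyloxy enone 6 (not isolated)
Conditions: Cu(OTf)2 (2 mol %), O,O'-[(S)-1,1'-binaphthalene-2,2'-diyl] N,N-bis[(R)-1-phenylethyl]phosphoramidite (4 mol %), toluene, −30 °C; TMSOTf, then Et3N; pentane, filtration, concentration; mCPBA, NaHCO3, CH2Cl2, −20 °C; citric acid, MeOH, 0 °C
Reagents that add atoms: mCPBA (3-chloroperoxybenzoic acid), O=C(OO)c1cccc(Cl)c1
Why: The dialkylzinc reduces divalent copper to monovalent copper, which with the phosphoramidite forms a chiral isopropylcopper–zinc species; this binds one of the two homotopic enone alkenes of 2, adds at the β-carbon through a trivalent copper intermediate and reductively eliminates to form the C5–isopropyl bond, leaving zinc dienolate 4. The closest known reaction type is the copper–phosphoramidite 1,4-addition of dialkylzincs to cyclohexadienones and benzoquinone monoketals with silyl trapping of the zinc enolate, followed by Rubottom oxidation of a 2-silyloxy-1,3-diene. No ring is closed. C5 is set by the ligand, which selects the alkene face. C6 is set by C5: the peracid epoxidises the enol ether C1=C6 bond of 5 anti to the isopropyl group, and opening of the silyloxy oxirane with 1,4-silyl shift gives 6 with oxygen trans to isopropyl, which is also the preferred arrangement should C6 epimerise. Mono-addition is secured because 4 is an enolate and no longer an acceptor; chemoselective oxidation is secured by the much higher electron density of the silyl enol ether compared with the C2=C3 alkene. Survival of the ketal is addressed by quenching the silyl triflate with amine, buffering the peracid and cleaving the O–Si bond with methanolic citric acid.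

Step 3
Reactants: 8 1,4-dioxane-2,5-diol (glycolaldehyde dimer), 9 ethyl 2-(triphenyl-λ5-phosphanylidene)propanoate
Product: 10 ethyl (2E)-4-hydroxy-2-methylbut-2-enoate
Conditions: CH2Cl2, reflux
Reagents that add atoms: none
Why: Wittig olefination; the dimer equilibrates with monomeric glycolaldehyde, and the stabilised α-branched ylide gives the trisubstituted enoate with ester and CH2OH trans (E).

Step 4
Reactants: 10 ethyl (2E)-4-hydroxy-2-methylbut-2-enoate
Product: 11 ethyl (2E)-4-[(tert-butyldiphenylsilyl)oxy]-2-methylbut-2-enoate
Conditions: TBDPSCl, imidazole, CH2Cl2, 0 °C → rt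
Reagents that add atoms: tert-butyl(chloro)diphenylsilane, CC(C)(C)[Si](Cl)(c1ccccc1)c1ccccc1
Why: Standard silylation of a primary allylic alcohol; TBDPS is chosen because it must outlast the acidic hydrolysis of step 9 and the TBS cleavage of step 12.

Step 5
Reactants: 11 ethyl (2E)-4-[(tert-butyldiphenylsilyl)oxy]-2-methylbut-2-enoate
Product: 12 (2E)-4-[(tert-butyldiphenylsilyl)oxy]-2-methylbut-2-enoic acid
Conditions: LiOH, THF/H2O, rt; 1 M HCl to pH 3
Reagents that add atoms: lithium hydroxide, [Li+].[OH-]
Why: Saponification of the ethyl ester; the hindered silyl ether and the E alkene are untouched, and acidification only to pH 3 keeps the silyl ether.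

Step 6
Reactants: 7 (5R,6R)-6-hydroxy-4,4-dimethoxy-5-(propan-2-yl)cyclohex-2-en-1-one, 12 (2E)-4-[(tert-butyldiphenylsilyl)oxy]-2-methylbut-2-enoic acid
Product: 13 (1R,6R)-5,5-dimethoxy-2-oxo-6-(propan-2-yl)cyclohex-3-en-1-yl (2E)-4-[(tert-butyldiphenylsilyl)oxy]-2-methylbut-2-enoate
Conditions: DCC, DMAP (cat.), CH2Cl2, 0 °C → rt
Reagents that add atoms: none
Why: Steglich esterification of the secondary α-ketol; the conditions are non-acidic for the ketal, and C6, should it enolise, returns to the favoured trans relation with isopropyl.

Step 7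
Reactants: 13 (1R,6R)-5,5-dimethoxy-2-oxo-6-(propan-2-yl)cyclohex-3-en-1-yl (2E)-4-[(tert-butyldiphenylsilyl)oxy]-2-methylbut-2-enoate
Product: 14 (1R,6R)-2-hydroxy-5,5-dimethoxy-6-(propan-2-yl)cyclohex-3-en-1-yl (2E)-4-[(tert-butyldiphenylsilyl)oxy]-2-methylbut-2-enoate (C2 carbinol of the ring unassigned)
Conditions: NaBH4, CeCl3·7H2O, MeOH, −78 °C
Reagents that add atoms: none
Why: Luche reduction gives 1,2-reduction of the enone without touching the enoate ester or the ketal; the new carbinol is temporary and is re-oxidised in step 13, so either epimer serves.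

Step 8
Reactants: 14 (1R,6R)-2-hydroxy-5,5-dimethoxy-6-(propan-2-yl)cyclohex-3-en-1-yl (2E)-4-[(tert-butyldiphenylsilyl)oxy]-2-methylbut-2-enoate
Product: 15 (1R,6R)-2-[(tert-butyldimethylsilyl)oxy]-5,5-dimethoxy-6-(propan-2-yl)cyclohex-3-en-1-yl (2E)-4-[(tert-butyldiphenylsilyl)oxy]-2-methylbut-2-enoate
Conditions: TBSCl, imidazole, DMF, rt
Reagents that add atoms: tert-butyl(chloro)dimethylsilane, CC(C)(C)[Si](C)(C)Cl
Why: Silylation with the chloride and imidazole avoids silyl triflates, which would ionise the allylic ketal; it is run directly on 14 so that the C6 ester has little time to migrate to the neighbouring hydroxyl.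

Step 9
Reactants: 15 (1R,6R)-2-[(tert-butyldimethylsilyl)oxy]-5,5-dimethoxy-6-(propan-2-yl)cyclohex-3-en-1-yl (2E)-4-[(tert-butyldiphenylsilyl)oxy]-2-methylbut-2-enoate
Product: 16 (1R,6R)-2-[(tert-butyldimethylsilyl)oxy]-5-oxo-6-(propan-2-yl)cyclohex-3-en-1-yl (2E)-4-[(tert-butyldiphenylsilyl)oxy]-2-methylbut-2-enoate
Conditions: PPTS, acetone/H2O, rt
Reagents that add atoms: water, O
Why: Acid-catalysed hydrolysis of an allylic dimethyl ketal, which ionises easily to a conjugated oxocarbenium ion, so a pyridinium salt suffices and both silyl ethers and the ester survive. The C4 ketone appears only after C1 has been masked, and no amine base meets this β-acyloxy ketone.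

Step 10
Reactants: 16 (1R,6R)-2-[(tert-butyldimethylsilyl)oxy]-5-oxo-6-(propan-2-yl)cyclohex-3-en-1-yl (2E)-4-[(tert-butyldiphenylsilyl)oxy]-2-methylbut-2-enoate
Product: 17 (1R,5S,6S)-2-[(tert-butyldimethylsilyl)oxy]-5-hydroxy-6-(propan-2-yl)cyclohex-3-en-1-yl (2E)-4-[(tert-butyldiphenylsilyl)oxy]-2-methylbut-2-enoate
Conditions: NaBH4, CeCl3·7H2O, MeOH, −78 °C
Reagents that add atoms: none
Why: Luche 1,2-reduction; hydride is expected to enter the face of the C4 carbonyl opposite the adjacent C5 isopropyl group, as in hydride reductions of 6-isopropylcyclohex-2-enones, placing the new hydroxyl cis to isopropyl (the 4S centre of 23). The C6 ester is 1,3-trans to this hydroxyl and cannot migrate to it.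

Step 11
Reactants: 17 (1R,5S,6S)-2-[(tert-butyldimethylsilyl)oxy]-5-hydroxy-6-(propan-2-yl)cyclohex-3-en-1-yl (2E)-4-[(tert-butyldiphenylsilyl)oxy]-2-methylbut-2-enoate, 18 2-methylpropanoyl chloride (isobutyryl chloride)
Product: 19 (1R,5S,6S)-2-[(tert-butyldimethylsilyl)oxy]-5-[(2-methylpropanoyl)oxy]-6-(propan-2-yl)cyclohex-3-en-1-yl (2E)-4-[(tert-butyldiphenylsilyl)oxy]-2-methylbut-2-enoate
Conditions: pyridine, DMAP (cat.), CH2Cl2, 0 °C
Reagents that add atoms: none
Why: DMAP-catalysed acylation of the secondary allylic alcohol proceeds with retention at C4; all other hydroxyls are silylated.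

Step 12
Reactants: 19 (1R,5S,6S)-2-[(tert-butyldimethylsilyl)oxy]-5-[(2-methylpropanoyl)oxy]-6-(propan-2-yl)cyclohex-3-en-1-yl (2E)-4-[(tert-butyldiphenylsilyl)oxy]-2-methylbut-2-enoate
Product: 20 (1R,5S,6S)-2-hydroxy-5-[(2-methylpropanoyl)oxy]-6-(propan-2-yl)cyclohex-3-en-1-yl (2E)-4-[(tert-butyldiphenylsilyl)oxy]-2-methylbut-2-enoate (C2 carbinol of the ring unassigned)
Conditions: HF·pyridine, pyridine, THF, 0 °C → rt
Reagents that add atoms: none
Why: Pyridine-buffered HF cleaves the tert-butyldimethylsilyl ether well before the tert-butyldiphenylsilyl ether, and the weakly acidic medium suppresses migration of the C6 ester to the freed C1 hydroxyl.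

Step 13
Reactants: 20 (1R,5S,6S)-2-hydroxy-5-[(2-methylpropanoyl)oxy]-6-(propan-2-yl)cyclohex-3-en-1-yl (2E)-4-[(tert-butyldiphenylsilyl)oxy]-2-methylbut-2-enoate
Product: 21 (1R,5S,6S)-5-[(2-methylpropanoyl)oxy]-2-oxo-6-(propan-2-yl)cyclohex-3-en-1-yl (2E)-4-[(tert-butyldiphenylsilyl)oxy]-2-methylbut-2-enoate
Conditions: Dess–Martin periodinane, pyridine, CH2Cl2, 0 °C → rt
Reagents that add atoms: none
Why: Dess–Martin oxidation of the allylic alcohol under buffered, non-basic conditions restores the C1 enone. Both C1 epimers converge, and C6 keeps its preferred trans relation to isopropyl.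

Step 14
Reactants: 21 (1R,5S,6S)-5-[(2-methylpropanoyl)oxy]-2-oxo-6-(propan-2-yl)cyclohex-3-en-1-yl (2E)-4-[(tert-butyldiphenylsilyl)oxy]-2-methylbut-2-enoate
Product: 22 (1R,5S,6S)-3-(hydroxymethyl)-5-[(2-methylpropanoyl)oxy]-2-oxo-6-(propan-2-yl)cyclohex-3-en-1-yl (2E)-4-[(tert-butyldiphenylsilyl)oxy]-2-methylbut-2-enoate
Conditions: aq. HCHO (37 %), DMAP, THF/H2O, rt
Reagents that add atoms: formaldehyde, C=O
Why: Morita–Baylis–Hillman reaction: DMAP adds reversibly to C3, the enolate is hydroxymethylated at C2 by formaldehyde, and loss of the catalyst restores the enone. The reaction type is known for cyclohex-2-enones in aqueous THF, and no stereocentre is formed.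

Step 15
Reactants: 22 (1R,5S,6S)-3-(hydroxymethyl)-5-[(2-methylpropanoyl)oxy]-2-oxo-6-(propan-2-yl)cyclohex-3-en-1-yl (2E)-4-[(tert-butyldiphenylsilyl)oxy]-2-methylbut-2-enoate
Product: 23 (1R,5S,6S)-3-(hydroxymethyl)-5-[(2-methylpropanoyl)oxy]-2-oxo-6-(propan-2-yl)cyclohex-3-en-1-yl (2E)-4-hydroxy-2-methylbut-2-enoate
Conditions: HF·pyridine, THF, rt
Reagents that add atoms: none
Why: Fluoride cleavage of the primary silyl ether under weakly acidic conditions should leave the enone, both esters and the α-acyloxy ketone intact and release 23.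

## Compound list

1 | 4-methoxyphenol | COc1ccc(O)cc1 | starting material
2 | 4,4-dimethoxycyclohexa-2,5-dien-1-one | COC1(OC)C=CC(=O)C=C1 | intermediate
3 | diisopropylzinc | CC(C)[Zn]C(C)C | starting material
4 | isopropylzinc (3R)-4,4-dimethoxy-3-(propan-2-yl)cyclohexa-1,5-dien-1-olate | CC(C)[Zn]OC1=C[C@@H](C(C)C)C(OC)(OC)C=C1 | intermediate (not isolated)
5 | trimethyl{[(3R)-4,4-dimethoxy-3-(propan-2-yl)cyclohexa-1,5-dien-1-yl]oxy}silane | C[Si](C)(C)OC1=C[C@@H](C(C)C)C(OC)(OC)C=C1 | intermediate (not isolated)
6 | (5R,6R)-4,4-dimethoxy-5-(propan-2-yl)-6-[(trimethylsilyl)oxy]cyclohex-2-en-1-one | C[Si](C)(C)O[C@H]1C(=O)C=CC(OC)(OC)[C@@H]1C(C)C | intermediate (not isolated)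
7 | (5R,6R)-6-hydroxy-4,4-dimethoxy-5-(propan-2-yl)cyclohex-2-en-1-one | O[C@H]1C(=O)C=CC(OC)(OC)[C@@H]1C(C)C | intermediate
8 | 1,4-dioxane-2,5-diol (glycolaldehyde dimer) | OC1COC(O)CO1 | starting material
9 | ethyl 2-(triphenyl-λ5-phosphanylidene)propanoate | CCOC(=O)C(C)=P(c1ccccc1)(c1ccccc1)c1ccccc1 | starting material
10 | ethyl (2E)-4-hydroxy-2-methylbut-2-enoate | CCOC(=O)/C(C)=C/CO | intermediate
11 | ethyl (2E)-4-[(tert-butyldiphenylsilyl)oxy]-2-methylbut-2-enoate | CCOC(=O)/C(C)=C/CO[Si](c1ccccc1)(c1ccccc1)C(C)(C)C | intermediate
12 | (2E)-4-[(tert-butyldiphenylsilyl)oxy]-2-methylbut-2-enoic acid | C/C(=C\CO[Si](c1ccccc1)(c1ccccc1)C(C)(C)C)C(=O)O | intermediate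
13 | (1R,6R)-5,5-dimethoxy-2-oxo-6-(propan-2-yl)cyclohex-3-en-1-yl (2E)-4-[(tert-butyldiphenylsilyl)oxy]-2-methylbut-2-enoate | C/C(=C\CO[Si](c1ccccc1)(c1ccccc1)C(C)(C)C)C(=O)O[C@H]1C(=O)C=CC(OC)(OC)[C@@H]1C(C)C | intermediate
14 | (1R,6R)-2-hydroxy-5,5-dimethoxy-6-(propan-2-yl)cyclohex-3-en-1-yl (2E)-4-[(tert-butyldiphenylsilyl)oxy]-2-methylbut-2-enoate, ring C2 carbinol unassigned | C/C(=C\CO[Si](c1ccccc1)(c1ccccc1)C(C)(C)C)C(=O)O[C@H]1C(O)C=CC(OC)(OC)[C@@H]1C(C)C | intermediate
15 | (1R,6R)-2-[(tert-butyldimethylsilyl)oxy]-5,5-dimethoxy-6-(propan-2-yl)cyclohex-3-en-1-yl (2E)-4-[(tert-butyldiphenylsilyl)oxy]-2-methylbut-2-enoate, ring C2 unassigned | C/C(=C\CO[Si](c1ccccc1)(c1ccccc1)C(C)(C)C)C(=O)O[C@H]1C(O[Si](C)(C)C(C)(C)C)C=CC(OC)(OC)[C@@H]1C(C)C | intermediate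
16 | (1R,6R)-2-[(tert-butyldimethylsilyl)oxy]-5-oxo-6-(propan-2-yl)cyclohex-3-en-1-yl (2E)-4-[(tert-butyldiphenylsilyl)oxy]-2-methylbut-2-enoate, ring C2 unassigned | C/C(=C\CO[Si](c1ccccc1)(c1ccccc1)C(C)(C)C)C(=O)O[C@H]1C(O[Si](C)(C)C(C)(C)C)C=CC(=O)[C@@H]1C(C)C | intermediate
17 | (1R,5S,6S)-2-[(tert-butyldimethylsilyl)oxy]-5-hydroxy-6-(propan-2-yl)cyclohex-3-en-1-yl (2E)-4-[(tert-butyldiphenylsilyl)oxy]-2-methylbut-2-enoate, ring C2 unassigned | C/C(=C\CO[Si](c1ccccc1)(c1ccccc1)C(C)(C)C)C(=O)O[C@H]1C(O[Si](C)(C)C(C)(C)C)C=C[C@H](O)[C@@H]1C(C)C | intermediate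
18 | 2-methylpropanoyl chloride (isobutyryl chloride) | CC(C)C(Cl)=O | starting material
19 | (1R,5S,6S)-2-[(tert-butyldimethylsilyl)oxy]-5-[(2-methylpropanoyl)oxy]-6-(propan-2-yl)cyclohex-3-en-1-yl (2E)-4-[(tert-butyldiphenylsilyl)oxy]-2-methylbut-2-enoate, ring C2 unassigned | C/C(=C\CO[Si](c1ccccc1)(c1ccccc1)C(C)(C)C)C(=O)O[C@H]1C(O[Si](C)(C)C(C)(C)C)C=C[C@H](OC(=O)C(C)C)[C@@H]1C(C)C | intermediate
20 | (1R,5S,6S)-2-hydroxy-5-[(2-methylpropanoyl)oxy]-6-(propan-2-yl)cyclohex-3-en-1-yl (2E)-4-[(tert-butyldiphenylsilyl)oxy]-2-methylbut-2-enoate, ring C2 unassigned | C/C(=C\CO[Si](c1ccccc1)(c1ccccc1)C(C)(C)C)C(=O)O[C@H]1C(O)C=C[C@H](OC(=O)C(C)C)[C@@H]1C(C)C | intermediate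
21 | (1R,5S,6S)-5-[(2-methylpropanoyl)oxy]-2-oxo-6-(propan-2-yl)cyclohex-3-en-1-yl (2E)-4-[(tert-butyldiphenylsilyl)oxy]-2-methylbut-2-enoate | C/C(=C\CO[Si](c1ccccc1)(c1ccccc1)C(C)(C)C)C(=O)O[C@H]1C(=O)C=C[C@H](OC(=O)C(C)C)[C@@H]1C(C)C | intermediate
22 | (1R,5S,6S)-3-(hydroxymethyl)-5-[(2-methylpropanoyl)oxy]-2-oxo-6-(propan-2-yl)cyclohex-3-en-1-yl (2E)-4-[(tert-butyldiphenylsilyl)oxy]-2-methylbut-2-enoate | C/C(=C\CO[Si](c1ccccc1)(c1ccccc1)C(C)(C)C)C(=O)O[C@H]1C(=O)C(CO)=C[C@H](OC(=O)C(C)C)[C@@H]1C(C)C | intermediate
23 | (1R,5S,6S)-3-(hydroxymethyl)-5-[(2-methylpropanoyl)oxy]-2-oxo-6-(propan-2-yl)cyclohex-3-en-1-yl (2E)-4-hydroxy-2-methylbut-2-enoate | C/C(=C\CO)C(=O)O[C@H]1C(=O)C(CO)=C[C@H](OC(=O)C(C)C)[C@@H]1C(C)C | target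

## Step count and risks

Total: 15 steps. Longest linear sequence: 13 steps (3, 4, 5, then 6–15), running from glycolaldehyde dimer 8 and ylide 9 through acid 12 to 23. The ring-building branch from 4-methoxyphenol 1 (steps 1, 2, then 6–15) is 12 steps and joins at step 6.

**Step 2 (key step).** The most likely failure is loss of the ketal: the silyl triflate, or acid released later, can ionise C4, and loss of the C5 proton then aromatises the ring to a 4-methoxyphenol derivative, which is strongly downhill. A lesser concern is lower enantioselectivity with the branched zinc reagent. Fallback: separate C–C bond formation from oxygenation so that no silyl triflate is used. The same copper-catalysed addition of 3 to 2 is quenched with aqueous NH4Cl to give (5S)-4,4-dimethoxy-5-(propan-2-yl)cyclohex-2-en-1-one F1. Kinetic deprotonation at C6 with LDA in THF at −78 °C gives the cross-conjugated lithium dienolate, which is hydroxylated with 2-(benzenesulfonyl)-3-phenyloxaziridine anti to the isopropyl group; aqueous NH4Cl work-up then gives 7. This sets out from 2 and returns to the route at 7.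

**Step 10.** The most likely failure is poor or reversed facial selectivity. Axial delivery to the conformer with an equatorial isopropyl group would give the 4,5-trans alcohol, and a slow reduction also risks loss of the C6 carboxylate from this β-acyloxy ketone. Fallback: use the other epimer by inversion. The trans alcohol (1R,5R,6S)-2-[(tert-butyldimethylsilyl)oxy]-5-hydroxy-6-(propan-2-yl)cyclohex-3-en-1-yl (2E)-4-[(tert-butyldiphenylsilyl)oxy]-2-methylbut-2-enoate F2, obtained from 16, is esterified under Mitsunobu conditions (isobutyric acid, PPh3, DIAD, toluene, 0 °C → rt). SN2 inversion at the allylic carbon gives 19 directly. Any 17 formed alongside is acylated as in step 11, so both epimers converge. This sets out from 16 and returns at 19.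

**Step 14.** The most likely failure is slow hydroxymethylation together with attack of the nucleophilic catalyst or hydroxide on the activated C6 ester (deacylation) during long exposure to aqueous base. Fallback: install the carbon by cross-coupling. α-Iodination of 21 (I2, pyridine, CH2Cl2, rt) gives (1R,5R,6S)-3-iodo-5-[(2-methylpropanoyl)oxy]-2-oxo-6-(propan-2-yl)cyclohex-3-en-1-yl (2E)-4-[(tert-butyldiphenylsilyl)oxy]-2-methylbut-2-enoate F3. Stille coupling with (tributylstannyl)methanol under the zerovalent palladium complex Pd(PPh3)4 (dioxane, 80 °C) gives 22. This sets out from 21 and returns at 22.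

**Step 12.** The most likely failure is incomplete discrimination between the two silyl ethers (partial loss of the TBDPS group), with migration of the C6 ester to the free C1 hydroxyl as a second risk. Fallback: remove both silyl groups and re-protect selectively. Excess HF·pyridine at rt converts 19 into the diol (1R,5S,6S)-2-hydroxy-5-[(2-methylpropanoyl)oxy]-6-(propan-2-yl)cyclohex-3-en-1-yl (2E)-4-hydroxy-2-methylbut-2-enoate F4. TBDPSCl (1.05 equiv) with imidazole in CH2Cl2 at −20 °C then silylates only the primary allylic hydroxyl, relying on the large rate difference between a primary and a hindered secondary alcohol. This sets out from 19 and returns at 20.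

## Further compounds

F1 | step 2 | (5S)-4,4-dimethoxy-5-(propan-2-yl)cyclohex-2-en-1-one | O=C1C[C@@H](C(C)C)C(OC)(OC)C=C1
F2 | step 10 | (1R,5R,6S)-2-[(tert-butyldimethylsilyl)oxy]-5-hydroxy-6-(propan-2-yl)cyclohex-3-en-1-yl (2E)-4-[(tert-butyldiphenylsilyl)oxy]-2-methylbut-2-enoate, ring C2 unassigned | C/C(=C\CO[Si](c1ccccc1)(c1ccccc1)C(C)(C)C)C(=O)O[C@H]1C(O[Si](C)(C)C(C)(C)C)C=C[C@@H](O)[C@@H]1C(C)C
F3 | step 14 | (1R,5R,6S)-3-iodo-5-[(2-methylpropanoyl)oxy]-2-oxo-6-(propan-2-yl)cyclohex-3-en-1-yl (2E)-4-[(tert-butyldiphenylsilyl)oxy]-2-methylbut-2-enoate | C/C(=C\CO[Si](c1ccccc1)(c1ccccc1)C(C)(C)C)C(=O)O[C@H]1C(=O)C(I)=C[C@H](OC(=O)C(C)C)[C@@H]1C(C)C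
F4 | step 12 | (1R,5S,6S)-2-hydroxy-5-[(2-methylpropanoyl)oxy]-6-(propan-2-yl)cyclohex-3-en-1-yl (2E)-4-hydroxy-2-methylbut-2-enoate, ring C2 unassigned | C/C(=C\CO)C(=O)O[C@H]1C(O)C=C[C@H](OC(=O)C(C)C)[C@@H]1C(C)C
A1 | alternative 1 | (1S,5R,6R)-3-{[(tert-butyldimethylsilyl)oxy]methyl}-5-hydroxy-4-oxo-6-(prop-1-en-2-yl)cyclohex-2-en-1-yl 2-methylpropanoate | O[C@H]1C(=O)C(CO[Si](C)(C)C(C)(C)C)=C[C@H](OC(=O)C(C)C)[C@@H]1C(C)=C
A2 | alternative 1 | (3Z,5R)-3-{[(tert-butyldimethylsilyl)oxy]methyl}-7-methyl-1,2-dioxoocta-3,6-dien-5-yl 2-methylpropanoate | O=CC(=O)/C(CO[Si](C)(C)C(C)(C)C)=C\[C@H](OC(=O)C(C)C)C=C(C)C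
A3 | alternative 2 | methyl 7-isopropyl-8-[(4-methoxybenzyl)oxy]-3-oxo-2-oxabicyclo[2.2.2]oct-5-ene-4-carboxylate, alkoxy endo and isopropyl exo, single enantiomer | COc1ccc(CO[C@H]2[C@@]3(C(=O)OC)C=C[C@H](OC3=O)[C@@H]2C(C)C)cc1
A4 | alternative 2 | methyl 2-oxo-2H-pyran-3-carboxylate | COC(=O)C1=CC=COC1=O
A5 | alternative 2 | 1-methoxy-4-({[(1E)-3-methylbut-1-en-1-yl]oxy}methyl)benzene | COc1ccc(CO/C=C/C(C)C)cc1
A6 | alternative 3 | (1S,3S)-5-methylidene-2-(propan-2-yl)cyclohexane-1,3-diol | O[C@H]1CC(=C)C[C@H](O)C1C(C)C
A7 | alternative 3 | 2-(propan-2-yl)propane-1,3-diol | CC(C)C(CO)CO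
A8 | alternative 3 | 2-methylidenepropane-1,3-diyl diacetate | CC(=O)OCC(=C)COC(C)=O
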